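The ratio of initiator charges, Saturday's over Friday's, is 1.61, and the bench rule for chain reactions lets the rate follow its square root, 1.27. Read as first-order decay, substrate falls between 2.50 h and 8.00 h at 0.131 h⁻¹ on Friday and 0.197 h⁻¹ on Saturday, a ratio of 1.50, while the readings out to 15.0 h, closer to the scatter, give 1.04, so the square root stands between two readings and is kept as a working rule.

| flask | substrate | partner | scavenger | initiator | remark | time |
|---|---|---|---|---|---|---|
| Friday's | 0.071 M | 0.071 M (fed, over 2.0 h) | 0.0852 M | 1.8 mM | run made earlier |  |
| Saturday's | 0.071 M | 0.071 M (fed, over 2.0 h) | 0.0852 M | 2.9 mM | run made earlier |  |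
| flask | 0.071 M | 0.0710 M (fed, over 2.0 h) | 0.0852 M | 1.3 mM |  | 25 h |

| run | time / h | substrate / % | target / % |
|---|---|---|---|
| Friday's | 2.50 | 80 | 18 |
| Friday's | 5.00 | 56 | 43 |
| Friday's | 8.00 | 39 | 63 |
| Friday's | 15.0 | 9 | 92 |
| Friday's | 30.0 | 0 | 101 |
| Saturday's | 2.50 | 77 | 24 |
| Saturday's | 8.00 | 26 | 75 |
| Saturday's | 15.0 | 8 | 91 |
| Saturday's | 20.0 | 3 | 97 |
| Saturday's | 30.0 | 0 | 99 |

(each reading ± 2 percentage points)

1. part of the substrate that has reacted at 25 h
2. share of the unused partner that is free and not bound as idle adduct, at 25 h

- the earlier runs do not show how much of partner is bound; that part of a forecast is a guess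

Scaled to this flask's initiator and averaged over both runs, the rule gives 0.122 h⁻¹. A partner molecule enters on average at 1.00 h, so the present reckoning takes its chance of still being unreacted at 25 h, the survivor share, as 5.40%, which makes 94.6% of the substrate reacted. In both runs target rises as substrate falls, so these two go one for one within the scatter, and, taking one partner per substrate, the border of the rule is the charge ratio of partner to substrate: here it is 1.00, so the two runs cannot tell which of the two charges the decay follows, and a flask charged below that ratio is reckoned here, with the same survivor share, as the ratio times the reacted share of partner. The runs say nothing on binding.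

The forecast gives 95% (90% to 98%) and, for free partner, 35% (5% to 85%), calling the latter “a pure guess”. The flask gives 95.2% and 99.9%.

    partner + first chain carrier → target + second chain carrier (k = 59000 M⁻¹ s⁻¹)
    substrate + initiating radical → capped initiator + first chain carrier (k = 1.10 × 10⁶ M⁻¹ s⁻¹)
    initiator → 2 initiating radical (k = 3.30 × 10⁻⁶ min⁻¹)
    partner + released group ⇌ idle adduct, settled at all times (K = 16.0 M⁻¹)
    substrate + second chain carrier → released group + first chain carrier (k = 2.30 × 10⁵ M⁻¹ s⁻¹)
    scavenger + released group → scavenged by-product (k = 4.70 M⁻¹ min⁻¹)
    2 first chain carrier → ended chains (k = 2.00 × 10⁸ M⁻¹ s⁻¹)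

At 25 h this flask holds 4.8% of its substrate and 4.8% of its partner, against the survivor share of 5.40%. At 25.0 h in this flask the step of substrate with the second chain carrier has a half-life of 5.5 h, short against the time, and uses substrate 850 times as fast as the step with the initiating radical. A neighbouring flask, the same but with 0.018 M of partner, the limiting reagent, has a charge ratio of 0.254, and the survivor share gives there 24.0% of substrate reacted; that flask gives 24.2%, with 4.78% of its partner left.

(Readings and results stem from a simulated flask with made-up constants, noise included.)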